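**Plan**

- Numbering: C1 is the carboxyl carbon and the main chain runs to C14; the 1,2-dioxine ring is O–O/C3/C4/C5/C6. Retrosynthesis: the C6 ethyl group is traced back to a C6 ethynyl group (a slim, cation-stabilizing helper), and then the two ring C–C bonds on either side of the ring alkene, C5–C6 and C3–C4, are cut in one operation.
- Enabling feature: the cis C4=C5 bond of the six-membered peroxide ring sits between two carbons (C3 and C6) that each carry a peroxide oxygen. Each is therefore a latent peroxycarbenium ion, and the CH=C(Et) unit is a cis-vinylene bis-nucleophile, available as the Z-1,2-distannylalkene from but-1-yne.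
- Forward: two Cu-catalyzed asymmetric conjugate additions build the C7–C14 chain (C10 first, then C8). The ester is converted to a silylalkynyl ketone and then to its methoxy silylperoxy ketal, which carries C6 and the O–O unit.
- Ring: in one pot, peroxycarbenium alkenylation (C5–C6) is followed by a peroxy-Prins-type closure with a malonaldehyde ester acetal (C3–C4). Ester hydrolysis with C-desilylation and diimide reduction of ethynyl to ethyl finish the route.
- Stereochemistry: C10 and C8 come from catalyst control. C3 is set relative to C6 by the chair-like ring closure (ethynyl axial, chain and acetate arm equatorial). The sense of the ring relative to the chain is not induced, so the (3R,6R) ring diastereomer is separated after the key step.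

Key step: step 10

Remark on the chemistry: no 1,3-induction from C8 to C6 is assumed, and the ligand antipodes in steps 1 and 4 are assigned by analogy with related enoates and are exchanged if the opposite sense is found.

**Step 1**
Reactants: 1 methyl (E)-pent-2-enoate; 2 n-butylmagnesium bromide
Product: 3 methyl (S)-3-ethylheptanoate
Conditions: CuI (cat.), (R)-Tol-BINAP (cat.), t-BuOMe, −40 °C; then 1 M HCl
Reagents that add atoms: none
Why: Cu-catalyzed asymmetric conjugate addition of a Grignard reagent to an (E)-enoate, in which the chiral Cu–bisphosphine complex directs butyl to one face of C3 and so sets the center that becomes C10 as (S).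

**Step 2**
Reactants: 3 methyl (S)-3-ethylheptanoate
Product: 4 (S)-3-ethylheptanal
Conditions: i-Bu2AlH, CH2Cl2, −78 °C; then 1 M HCl
Reagents that add atoms: none
Why: Partial reduction of the ester stops at the aldehyde because the tetrahedral aluminate is stable at low temperature, and the stereocenter is not involved.

**Step 3**
Reactants: 4 (S)-3-ethylheptanal; 5 trimethyl phosphonoacetate
Product: 6 methyl (2E,5S)-5-ethylnon-2-enoate
Conditions: NaH, THF, 0 °C to rt
Reagents that add atoms: none
Why: Horner–Wadsworth–Emmons olefination of an unhindered aldehyde with a stabilized phosphonate anion should give the (E)-enoate under thermodynamic control of the oxaphosphetane.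

**Step 4**
Reactants: 6 methyl (2E,5S)-5-ethylnon-2-enoate; 7 methylmagnesium bromide
Product: 8 methyl (3S,5S)-5-ethyl-3-methylnonanoate
Conditions: CuI (cat.), (S)-Tol-BINAP (cat.), t-BuOMe, −20 °C; then 1 M HCl
Reagents that add atoms: none
Why: The same Cu-catalyzed asymmetric conjugate addition under catalyst control, now with the opposite ligand antipode because methyl must enter the opposite enoate face, sets the center that becomes C8 as (S) without influence from the remote C5 center.

**Step 5**
Reactants: 8 methyl (3S,5S)-5-ethyl-3-methylnonanoate; 9 ethynyltrimethylsilane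
Product: 10 (5S,7S)-7-ethyl-5-methyl-1-(trimethylsilyl)undec-1-yn-3-one
Conditions: 9, n-BuLi, THF, −78 °C; BF3·OEt2, then 8, −78 °C; H2O
Reagents that add atoms: none
Why: BF3-promoted acylation of a lithium acetylide by an ester stops at the ynone because the boron-bound tetrahedral adduct survives until work-up.

**Step 6**
Reactants: 10 (5S,7S)-7-ethyl-5-methyl-1-(trimethylsilyl)undec-1-yn-3-one
Product: 11 [(5S,7S)-7-ethyl-3,3-dimethoxy-5-methylundec-1-yn-1-yl]trimethylsilane
Conditions: HC(OMe)3, MeOH, p-TsOH (cat.), rt
Reagents that add atoms: trimethyl orthoformate COC(OC)OC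
Why: Acid-catalyzed ketalization driven by the orthoformate as water scavenger, with the silyl group shielding the alkyne terminus from conjugate addition of methanol.

**Step 7**
Reactants: 11 [(5S,7S)-7-ethyl-3,3-dimethoxy-5-methylundec-1-yn-1-yl]trimethylsilane
Product: 12 (5S,7S)-7-ethyl-3-methoxy-5-methyl-1-(trimethylsilyl)undec-1-yn-3-yl hydroperoxide (both C3 epimers)
Conditions: H2O2 (anhydrous, in Et2O), camphorsulfonic acid (cat.), 0 °C, stopped at partial conversion
Reagents that add atoms: hydrogen peroxide OO
Why: Acid-catalyzed exchange of one methoxy group for hydroperoxide through the propargylic oxocarbenium ion (perhydrolysis of a ketal); the new acetal center forms as both epimers, which does not matter because it is ionized in step 10.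

**Step 8**
Reactants: 12 (5S,7S)-7-ethyl-3-methoxy-5-methyl-1-(trimethylsilyl)undec-1-yn-3-yl hydroperoxide
Product: 13 triethyl({(5S,7S)-7-ethyl-3-methoxy-5-methyl-1-(trimethylsilyl)undec-1-yn-3-yl}peroxy)silane (both C3 epimers)
Conditions: Et3SiCl, imidazole, CH2Cl2, 0 °C
Reagents that add atoms: chlorotriethylsilane CC[Si](Cl)(CC)CC
Why: O-Silylation of the hydroperoxide gives a chromatographically stable silyl peroxyketal whose silyl group later acts as the leaving group on oxygen.

**Step 9**
Reactants: 14 but-1-yne; 15 hexamethylditin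
Product: 16 (Z)-1,2-bis(trimethylstannyl)but-1-ene
Conditions: Pd(PPh3)4 (cat.), THF, 65 °C, sealed tube
Reagents that add atoms: none
Why: Pd-catalyzed distannylation of a terminal alkyne proceeds by oxidative addition of the Sn–Sn bond, syn insertion and reductive elimination, so only the Z isomer with both tin groups cis should form.

**Step 10**
Reactants: 13 triethyl({(5S,7S)-7-ethyl-3-methoxy-5-methyl-1-(trimethylsilyl)undec-1-yn-3-yl}peroxy)silane; 16 (Z)-1,2-bis(trimethylstannyl)but-1-ene; 17 methyl 3,3-dimethoxypropanoate
Product: 20 methyl 2-[(3R,6R)-4-ethyl-6-[(2S,4S)-4-ethyl-2-methyloctyl]-6-[(trimethylsilyl)ethynyl]-3,6-dihydro-1,2-dioxin-3-yl]acetate, via stannyl allyl silyl peroxide 18 (not isolated), via mixed peroxyacetal 19 (not isolated)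
Conditions: 16, Me3SiOTf, 2,6-di-tert-butyl-4-methylpyridine, CH2Cl2, −78 °C; then 17, Me3SiOTf, −78 to −40 °C; chromatography
Reagents that add atoms: none
Why: Proposed new method: Me3SiOTf removes the methoxy group of 13 and the tertiary propargylic peroxycarbenium ion is attacked at the terminal CH–Sn carbon of 16 (the charge developing at C4 is stabilized by the ethyl group and the C5–Sn bond), and loss of Me3Sn+ with retention gives 18 with C6 cis to the remaining tin; the closest known reactions are the Lewis-acid allylation of monoperoxyketals by allylsilanes and allylstannanes and the annulation of silylperoxy ketals with alkenes. Acetal 17 then exchanges onto the silyl peroxide (as in the Me3SiOTf-mediated condensation of silyl peroxides with carbonyl compounds to 1,2,4-trioxanes) to give 19, and its secondary peroxycarbenium ion is captured by the internal vinylstannane, the peroxide counterpart of a silyl-Prins or vinylsilane-terminated acetal cyclization. The six-membered 1,2-dioxine ring closes in the 6-endo mode at the tin-bearing carbon C4, because only this path gives a β-stannyl-stabilized cation (at C5), and destannylation with retention leaves C3 and C6 cis on the new ring alkene and the ethyl group outside the ring. C3 is set relative to C6 in a chair-like transition state: the (E)-peroxycarbenium ion places CH2CO2Me equatorial, and the axial C4–Sn bond, which must overlap with the empty orbital at C5, tolerates only the slim alkynyl group in the 1,3-diaxial position at C6, so the branched chain is equatorial and the acetate arm ends cis to the alkynyl group (the future ethyl group). C6 is created in the first, intermolecular event, where the remote C8 and C10 centers give no useful facial bias; both ring senses are therefore expected and the (3R,6R) isomer 20 is separated from its (3S,6S) diastereomer by chromatography. The step needs ionization of C–OMe in preference to C–OO (the ether oxygen is the more basic site), reaction of the two tin centers in the order terminal then internal (secured by their substitution and by the intramolecularity of the second event) and freedom from protodestannylation (hindered pyridine base).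

**Step 11**
Reactants: 20 methyl 2-[(3R,6R)-4-ethyl-6-[(2S,4S)-4-ethyl-2-methyloctyl]-6-[(trimethylsilyl)ethynyl]-3,6-dihydro-1,2-dioxin-3-yl]acetate
Product: 21 2-[(3R,6R)-4-ethyl-6-[(2S,4S)-4-ethyl-2-methyloctyl]-6-ethynyl-3,6-dihydro-1,2-dioxin-3-yl]acetic acid
Conditions: LiOH, THF/MeOH/H2O, 0 °C; then 1 M HCl to pH 3–4 at 0 °C
Reagents that add atoms: lithium hydroxide [Li+].[OH-]
Why: Hydroxide hydrolyses the methyl ester and, in the same pot, cleaves the C-silyl group of the alkyne; the carboxylate formed first protects C2 against enolization, and low temperature is meant to keep the allylic peroxide from base-induced opening.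

**Step 12**
Reactants: 21 2-[(3R,6R)-4-ethyl-6-[(2S,4S)-4-ethyl-2-methyloctyl]-6-ethynyl-3,6-dihydro-1,2-dioxin-3-yl]acetic acid
Product: 22 2-[(3R,6R)-4,6-diethyl-6-[(2S,4S)-4-ethyl-2-methyloctyl]-3,6-dihydro-1,2-dioxin-3-yl]acetic acid (CNP0179105.1)
Conditions: KO2C–N=N–CO2K (excess), AcOH, MeOH, 0 °C to rt
Reagents that add atoms: none
Why: Diimide transfers hydrogen twice to the unhindered terminal alkyne through a cyclic transition state and leaves the O–O bond intact, while the trisubstituted ring alkene next to the quaternary carbon should react far more slowly.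

**Compound list**

1 | methyl (E)-pent-2-enoate | CC/C=C/C(=O)OC | starting material
2 | n-butylmagnesium bromide | CCCC[Mg]Br | starting material
3 | methyl (S)-3-ethylheptanoate | CCCC[C@H](CC)CC(=O)OC | intermediate
4 | (S)-3-ethylheptanal | CCCC[C@H](CC)CC=O | intermediate
5 | trimethyl phosphonoacetate | COC(=O)CP(=O)(OC)OC | starting material
6 | methyl (2E,5S)-5-ethylnon-2-enoate | CCCC[C@H](CC)C/C=C/C(=O)OC | intermediate
7 | methylmagnesium bromide | C[Mg]Br | starting material
8 | methyl (3S,5S)-5-ethyl-3-methylnonanoate | CCCC[C@H](CC)C[C@H](C)CC(=O)OC | intermediate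
9 | ethynyltrimethylsilane | C#C[Si](C)(C)C | starting material
10 | (5S,7S)-7-ethyl-5-methyl-1-(trimethylsilyl)undec-1-yn-3-one | CCCC[C@H](CC)C[C@H](C)CC(=O)C#C[Si](C)(C)C | intermediate
11 | [(5S,7S)-7-ethyl-3,3-dimethoxy-5-methylundec-1-yn-1-yl]trimethylsilane | CCCC[C@H](CC)C[C@H](C)CC(OC)(OC)C#C[Si](C)(C)C | intermediate
12 | (5S,7S)-7-ethyl-3-methoxy-5-methyl-1-(trimethylsilyl)undec-1-yn-3-yl hydroperoxide (both C3 epimers) | CCCC[C@H](CC)C[C@H](C)CC(OC)(OO)C#C[Si](C)(C)C | intermediate
13 | triethyl({(5S,7S)-7-ethyl-3-methoxy-5-methyl-1-(trimethylsilyl)undec-1-yn-3-yl}peroxy)silane (both C3 epimers) | CCCC[C@H](CC)C[C@H](C)CC(OC)(OO[Si](CC)(CC)CC)C#C[Si](C)(C)C | intermediate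
14 | but-1-yne | CCC#C | starting material
15 | hexamethylditin | C[Sn](C)(C)[Sn](C)(C)C | starting material
16 | (Z)-1,2-bis(trimethylstannyl)but-1-ene | CC/C(=C/[Sn](C)(C)C)[Sn](C)(C)C | intermediate
17 | methyl 3,3-dimethoxypropanoate | COC(OC)CC(=O)OC | starting material
18 | triethyl({(3Z,7S,9S)-9-ethyl-7-methyl-3-(trimethylstannyl)-5-[(trimethylsilyl)ethynyl]tridec-3-en-5-yl}peroxy)silane (both C5 epimers; not isolated) | CCCC[C@H](CC)C[C@H](C)CC(OO[Si](CC)(CC)CC)(C#C[Si](C)(C)C)/C=C(/CC)[Sn](C)(C)C | intermediate
19 | methyl 3-methoxy-3-({(3Z,7S,9S)-9-ethyl-7-methyl-3-(trimethylstannyl)-5-[(trimethylsilyl)ethynyl]tridec-3-en-5-yl}peroxy)propanoate (epimer mixture; not isolated) | CCCC[C@H](CC)C[C@H](C)CC(OOC(OC)CC(=O)OC)(C#C[Si](C)(C)C)/C=C(/CC)[Sn](C)(C)C | intermediate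
20 | methyl 2-[(3R,6R)-4-ethyl-6-[(2S,4S)-4-ethyl-2-methyloctyl]-6-[(trimethylsilyl)ethynyl]-3,6-dihydro-1,2-dioxin-3-yl]acetate | CCCC[C@H](CC)C[C@H](C)C[C@]1(C#C[Si](C)(C)C)C=C(CC)[C@@H](CC(=O)OC)OO1 | intermediate
21 | 2-[(3R,6R)-4-ethyl-6-[(2S,4S)-4-ethyl-2-methyloctyl]-6-ethynyl-3,6-dihydro-1,2-dioxin-3-yl]acetic acid | CCCC[C@H](CC)C[C@H](C)C[C@]1(C#C)C=C(CC)[C@@H](CC(=O)O)OO1 | intermediate
22 | 2-[(3R,6R)-4,6-diethyl-6-[(2S,4S)-4-ethyl-2-methyloctyl]-3,6-dihydro-1,2-dioxin-3-yl]acetic acid | CCCC[C@H](CC)C[C@H](C)C[C@]1(CC)C=C(CC)[C@@H](CC(=O)O)OO1 | target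

**Totals**

Total step count: 12. Longest linear sequence: 11 steps (steps 1–8, 10, 11, 12).

**Steps most likely to fail**

1. Step 10.
   - What may go wrong: heterolytic O–O fragmentation of the peroxycarbenium ions (Criegee- or Hock-type, with migration); protodestannylation of the vinyltin groups before C–C bond formation; and the lack of facial bias in the first alkenylation, which halves the throughput.
   - Fallback (known reactions, ring closed through C–O instead of C–C), setting out from 16 and 10 and returning at 20: tin–lithium exchange of 16 with MeLi at the less hindered CH–Sn should give [(Z)-2-(trimethylstannyl)but-1-en-1-yl]lithium F1. Addition of F1 to the carbonyl group of 10 gives the tertiary alcohol (3Z,7S,9S)-9-ethyl-7-methyl-3-(trimethylstannyl)-5-[(trimethylsilyl)ethynyl]tridec-3-en-5-ol F2. Stille coupling of F2 with commercial methyl (E)-3-iodoacrylate (Pd2(dba)3, AsPh3, CuI) gives methyl (2E,4Z,8S,10S)-4,10-diethyl-6-hydroxy-8-methyl-6-[(trimethylsilyl)ethynyl]tetradeca-2,4-dienoate F3. Acid-catalyzed exchange of the doubly activated tertiary hydroxyl group with H2O2 gives methyl (2E,4Z,8S,10S)-4,10-diethyl-6-hydroperoxy-8-methyl-6-[(trimethylsilyl)ethynyl]tetradeca-2,4-dienoate F4. Amine-catalyzed 6-exo oxa-Michael addition of the hydroperoxide to C3 (Et2NH, CF3CH2OH) then gives 20, with the same chromatographic separation of ring diastereomers.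

2. Step 7.
   - What may go wrong: over-exchange to the geminal dihydroperoxide, or acid-induced heterolysis of the tertiary propargylic hydroperoxide.
   - Fallback (carbonyl oxide route instead of ketal exchange), setting out from 10 and returning at 12: Wittig methylenation of 10 (Ph3PCH3Br, KOtBu) gives the enyne trimethyl[(5S,7S)-7-ethyl-5-methyl-3-methylideneundec-1-yn-1-yl]silane F5. Ozonolysis of F5 in MeOH/CH2Cl2 at −78 °C forms the carbonyl oxide at the disubstituted carbon, which methanol traps to give 12.

3. Step 11.
   - What may go wrong: base-induced Kornblum–DeLaMare fragmentation by removal of the C3 hydrogen, or E1cB opening of the ring with loss of the C3 configuration.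
   - Fallback (different ester, no hydroxide), setting out from 17 and returning at 21: Ti(OiPr)4-catalyzed transesterification of 17 with 2-(trimethylsilyl)ethanol gives 2-(trimethylsilyl)ethyl 3,3-dimethoxypropanoate F6. F6 is used in place of 17 in step 10 with 13 and 16; by way of 18 and the unisolated mixed peroxyacetal 2-(trimethylsilyl)ethyl 3-methoxy-3-({(3Z,7S,9S)-9-ethyl-7-methyl-3-(trimethylstannyl)-5-[(trimethylsilyl)ethynyl]tridec-3-en-5-yl}peroxy)propanoate F7 this should give 2-(trimethylsilyl)ethyl 2-[(3R,6R)-4-ethyl-6-[(2S,4S)-4-ethyl-2-methyloctyl]-6-[(trimethylsilyl)ethynyl]-3,6-dihydro-1,2-dioxin-3-yl]acetate F8. Buffered fluoride (Bu4NF/AcOH or tris(dimethylamino)sulfonium difluorotrimethylsilicate) removes the silylethyl ester and the alkynyl silyl group of F8 in one operation and gives 21.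

**Further compounds**

F1 | step 10 | [(Z)-2-(trimethylstannyl)but-1-en-1-yl]lithium | [Li]/C=C(/CC)[Sn](C)(C)C
F2 | step 10 | (3Z,7S,9S)-9-ethyl-7-methyl-3-(trimethylstannyl)-5-[(trimethylsilyl)ethynyl]tridec-3-en-5-ol (both C5 epimers) | CCCC[C@H](CC)C[C@H](C)CC(O)(C#C[Si](C)(C)C)/C=C(/CC)[Sn](C)(C)C
F3 | step 10 | methyl (2E,4Z,8S,10S)-4,10-diethyl-6-hydroxy-8-methyl-6-[(trimethylsilyl)ethynyl]tetradeca-2,4-dienoate (both C6 epimers) | CCCC[C@H](CC)C[C@H](C)CC(O)(C#C[Si](C)(C)C)/C=C(CC)\C=C\C(=O)OC
F4 | step 10 | methyl (2E,4Z,8S,10S)-4,10-diethyl-6-hydroperoxy-8-methyl-6-[(trimethylsilyl)ethynyl]tetradeca-2,4-dienoate (both C6 epimers) | CCCC[C@H](CC)C[C@H](C)CC(OO)(C#C[Si](C)(C)C)/C=C(CC)\C=C\C(=O)OC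
F5 | step 7 | trimethyl[(5S,7S)-7-ethyl-5-methyl-3-methylideneundec-1-yn-1-yl]silane | CCCC[C@H](CC)C[C@H](C)CC(=C)C#C[Si](C)(C)C
F6 | step 11 | 2-(trimethylsilyl)ethyl 3,3-dimethoxypropanoate | COC(OC)CC(=O)OCC[Si](C)(C)C
F7 | step 11 | 2-(trimethylsilyl)ethyl 3-methoxy-3-({(3Z,7S,9S)-9-ethyl-7-methyl-3-(trimethylstannyl)-5-[(trimethylsilyl)ethynyl]tridec-3-en-5-yl}peroxy)propanoate (epimer mixture) | CCCC[C@H](CC)C[C@H](C)CC(OOC(OC)CC(=O)OCC[Si](C)(C)C)(C#C[Si](C)(C)C)/C=C(/CC)[Sn](C)(C)C
F8 | step 11 | 2-(trimethylsilyl)ethyl 2-[(3R,6R)-4-ethyl-6-[(2S,4S)-4-ethyl-2-methyloctyl]-6-[(trimethylsilyl)ethynyl]-3,6-dihydro-1,2-dioxin-3-yl]acetate | CCCC[C@H](CC)C[C@H](C)C[C@]1(C#C[Si](C)(C)C)C=C(CC)[C@@H](CC(=O)OCC[Si](C)(C)C)OO1
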